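**Retrosynthetic overview**
1. The acetonide on O6'/O8' comes off last; before that, the E-alkene C1'=C2' is cut by cross-metathesis into (S)-6-vinyl-5,6-dihydro-2H-pyran-2-one and a C2'–C10' homoallylic acetate.
2. C3'–C4' is cut by a reagent-controlled allylboration that sets C4' anti to O6'. C9'–C10' is cut by a benzyl Wittig/hydrogenation pair. This leaves a six-carbon C4'–C9' unit with a carboxyl at C4' and a chloride at C9'.
3. The strategy rests on the syn-1,3-diol C5'H2–C6'(OH)–C7'H2–C8'(OH) of the side chain (numbered C1'–C10' outward from lactone C6). One aldolase step forms C7'–C8' and C5'–C6' from chloroacetaldehyde (C8', C9') and two acetaldehydes (C6'/C7' and C4'/C5') and sets both carbinol centres.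
4. Ring order: tetrahydropyran lactol (step 1, temporary carrier of the diol), then 1,3-dioxane acetonide (step 3, protecting ring), then the dihydropyranone by ring-closing metathesis (step 14), the only ring built that stays in the target.

Key step: step 1

Remark: lactol 5 is handled as its anomeric mixture (the anomeric centre disappears in step 2); the aldolase and both antipodes of Ipc2B(allyl) are taken as purchasable reagents.

**Step 1**
Reactants: 1 chloroacetaldehyde (aqueous solution); 2 acetaldehyde (2.2 equiv)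
Product: 5 (4R,6S)-6-(chloromethyl)tetrahydro-2H-pyran-2,4-diol, via (S)-4-chloro-3-hydroxybutanal 3 (not isolated), via (3R,5S)-6-chloro-3,5-dihydroxyhexanal 4 (not isolated)
Conditions: 2-deoxyribose-5-phosphate aldolase (E. coli, cell-free extract), H2O, NaHCO3 buffer pH 7.3, 1 and 2 co-fed over 3 h, 25 °C; acetone (protein removal), EtOAc extraction
Reagents that add atoms: none
Why: The active-site lysine of this Schiff-base aldolase condenses with acetaldehyde to an enamine, which adds to the carbonyl of chloroacetaldehyde (C7'–C8') and releases 3 on hydrolysis; 3 is accepted again and a second enamine adds to its aldehyde (C5'–C6') to give 4. The closest known reaction type is the enzymatic sequential aldol of acetaldehyde onto 2-substituted acetaldehydes to 2,4,6-trideoxyhexoses, which is known for this substrate pair. The single ring closes by attack of the C5 hydroxyl of 4 on the C1 aldehyde (6-exo-trig hemiacetalisation) to the tetrahydropyran lactol 5. Both new carbinol centres, C8' (S in 3 and 5 because chlorine raises the priority of C9') and C6' (R), are fixed by the active site, which presents the same face of each acceptor carbonyl to the enamine, so the two hydroxyls should come out syn. The step needs chloroacetaldehyde to act only as acceptor and the chain to stop after two additions: the enzyme accepts only acetaldehyde-type donors, cyclisation to the lactol withdraws the aldehyde from further addition, and slow co-feeding keeps the free aldehyde concentrations low enough to spare the enzyme.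

**Step 2**
Reactants: 5 (4R,6S)-6-(chloromethyl)tetrahydro-2H-pyran-2,4-diol
Product: 6 (4R,6S)-6-(chloromethyl)-4-hydroxytetrahydro-2H-pyran-2-one
Conditions: Br2, BaCO3, H2O, 20 °C, dark
Reagents that add atoms: none
Why: Bromine-water oxidation of a cyclic hemiacetal (aldose to aldonolactone type) is selective for the anomeric C–H over the secondary C4 carbinol, and no stereocentre is touched.

**Step 3**
Reactants: 6 (4R,6S)-6-(chloromethyl)-4-hydroxytetrahydro-2H-pyran-2-one
Product: 7 methyl 2-[(4R,6S)-6-(chloromethyl)-2,2-dimethyl-1,3-dioxan-4-yl]acetate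
Conditions: Me2C(OMe)2, MeOH, p-TsOH·H2O (cat.), 20 °C
Reagents that add atoms: 2,2-dimethoxypropane COC(C)(C)OC; methanol CO
Why: Acid-catalysed methanolysis of the δ-lactone and transketalisation in one pot, driven by trapping of the syn-1,3-diol as the cis-4,6-disubstituted 1,3-dioxane with both substituents equatorial; both stereocentres are carried over unchanged.

**Step 4**
Reactants: 7 methyl 2-[(4R,6S)-6-(chloromethyl)-2,2-dimethyl-1,3-dioxan-4-yl]acetate
Product: 8 methyl 2-[(4R,6S)-6-(acetoxymethyl)-2,2-dimethyl-1,3-dioxan-4-yl]acetate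
Conditions: Bu4NOAc (2 equiv), N-methylpyrrolidone, 100 °C
Reagents that add atoms: tetrabutylammonium acetate CC(=O)[O-].CCCC[N+](CCCC)(CCCC)CCCC
Why: SN2 displacement of the primary chloride by unsolvated acetate in a dipolar aprotic solvent occurs at the achiral CH2, so C6 keeps its configuration; heat is needed because the β-oxygen slows the substitution.

**Step 5**
Reactants: 8 methyl 2-[(4R,6S)-6-(acetoxymethyl)-2,2-dimethyl-1,3-dioxan-4-yl]acetate
Product: 9 methyl 2-[(4R,6S)-6-(hydroxymethyl)-2,2-dimethyl-1,3-dioxan-4-yl]acetate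
Conditions: K2CO3 (0.2 equiv), MeOH, 0 → 20 °C
Reagents that add atoms: none
Why: Base-catalysed transesterification (Zemplén type) removes the acetate as methyl acetate, while exchange at the methyl ester is degenerate in methanol and the acetonide is stable to base.

**Step 6**
Reactants: 9 methyl 2-[(4R,6S)-6-(hydroxymethyl)-2,2-dimethyl-1,3-dioxan-4-yl]acetate
Product: 10 methyl 2-[(4R,6S)-6-formyl-2,2-dimethyl-1,3-dioxan-4-yl]acetate
Conditions: TEMPO (0.1 equiv), PhI(OAc)2 (1.1 equiv), CH2Cl2, 20 °C; used at once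
Reagents that add atoms: none
Why: Oxoammonium (TEMPO) oxidation of a primary alcohol stops at the aldehyde under non-basic conditions, so the α-alkoxy stereocentre C6 should not epimerise.

**Step 7**
Reactants: 10 methyl 2-[(4R,6S)-6-formyl-2,2-dimethyl-1,3-dioxan-4-yl]acetate; 11 benzyltriphenylphosphonium chloride
Product: 13 methyl 2-[(4R,6S)-2,2-dimethyl-6-(2-phenylethenyl)-1,3-dioxan-4-yl]acetate, via benzylidenetriphenylphosphorane 12 (not isolated)
Conditions: 11, NaN(SiMe3)2 (1.0 equiv to 11), THF, 0 °C; then 10, −78 → 20 °C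
Reagents that add atoms: none
Why: Wittig olefination with a semi-stabilised ylide forms C9'=C10'; the ylide is pre-formed so that no free base meets the epimerisable aldehyde or the ester, and the expected E/Z mixture is of no consequence because the double bond is saturated in step 8.

**Step 8**
Reactants: 13 methyl 2-[(4R,6S)-2,2-dimethyl-6-(2-phenylethenyl)-1,3-dioxan-4-yl]acetate
Product: 14 methyl 2-[(4R,6R)-2,2-dimethyl-6-(2-phenylethyl)-1,3-dioxan-4-yl]acetate
Conditions: H2 (1 atm), 5% Pt/C, EtOAc, 20 °C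
Reagents that add atoms: none
Why: Heterogeneous catalytic hydrogenation of the styrenyl double bond, with platinum in a neutral aprotic solvent chosen over palladium to suppress hydrogenolysis of the allylic C6–O bond; the descriptor at C6 changes from S to R by priority only.

**Step 9**
Reactants: 14 methyl 2-[(4R,6R)-2,2-dimethyl-6-(2-phenylethyl)-1,3-dioxan-4-yl]acetate
Product: 15 2-[(4R,6R)-2,2-dimethyl-6-(2-phenylethyl)-1,3-dioxan-4-yl]acetaldehyde
Conditions: i-Bu2AlH (1.1 equiv), CH2Cl2, −78 °C; MeOH quench, aq. potassium sodium tartrate (KNaC4H4O6)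
Reagents that add atoms: none
Why: Partial reduction of a methyl ester with i-Bu2AlH at low temperature, where the tetrahedral aluminium hemiacetal, held by the β-dioxane oxygen, should persist until the quench and then release the aldehyde.

**Step 10**
Reactants: 15 2-[(4R,6R)-2,2-dimethyl-6-(2-phenylethyl)-1,3-dioxan-4-yl]acetaldehyde
Product: 17 (2R)-1-[(4S,6R)-2,2-dimethyl-6-(2-phenylethyl)-1,3-dioxan-4-yl]pent-4-en-2-ol, via diisopinocampheylborinate ester 16 (not isolated)
Conditions: (+)-Ipc2B(allyl) (from (−)-α-pinene, 1.3 equiv), Et2O, −78 °C; then NaOH, H2O2, 0 → 20 °C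
Reagents that add atoms: (+)-B-allyldiisopinocampheylborane C=CCB([C@@H]1[C@@H](C)[C@@H]2C[C@H](C1)C2(C)C)[C@@H]1[C@@H](C)[C@@H]2C[C@H](C1)C2(C)C
Why: Brown allylboration through a chair six-membered transition state, in which the isopinocampheyl groups of the (+)-reagent direct the allyl group to the Re face of the aldehyde and so set C4' as R (anti to O6'), the remote dioxane exerting little bias of its own.

**Step 11**
Reactants: 17 (2R)-1-[(4S,6R)-2,2-dimethyl-6-(2-phenylethyl)-1,3-dioxan-4-yl]pent-4-en-2-ol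
Product: 18 (2R)-1-[(4R,6R)-2,2-dimethyl-6-(2-phenylethyl)-1,3-dioxan-4-yl]pent-4-en-2-yl acetate
Conditions: Ac2O, pyridine, DMAP (cat.), CH2Cl2, 20 °C
Reagents that add atoms: acetic anhydride CC(=O)OC(C)=O
Why: DMAP-catalysed acylation of the only free hydroxyl, with retention at C4' because the C–O bond is not broken.

**Step 12**
Reactants: 19 acrolein
Product: 21 (S)-hexa-1,5-dien-3-ol, via diisopinocampheylborinate ester 20 (not isolated)
Conditions: (−)-Ipc2B(allyl) (from (+)-α-pinene), Et2O, −78 °C; then NaOH, H2O2, 0 → 20 °C; distillation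
Reagents that add atoms: (−)-B-allyldiisopinocampheylborane C=CCB([C@H]1[C@H](C)[C@H]2C[C@@H](C1)C2(C)C)[C@H]1[C@H](C)[C@H]2C[C@@H](C1)C2(C)C
Why: Brown allylboration (1,2-addition to the enal through a chair transition state), in which the (−)-reagent delivers allyl to the Si face and gives the (S)-carbinol that becomes lactone C6.

**Step 13**
Reactants: 21 (S)-hexa-1,5-dien-3-ol
Product: 22 (S)-hexa-1,5-dien-3-yl prop-2-enoate
Conditions: acryloyl chloride, Et3N, DMAP (cat.), CH2Cl2, 0 °C
Reagents that add atoms: acryloyl chloride C=CC(=O)Cl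
Why: O-acylation of the secondary allylic alcohol with an acid chloride under amine base, with retention because the C–O bond is not broken.

**Step 14**
Reactants: 22 (S)-hexa-1,5-dien-3-yl prop-2-enoate
Product: 23 (S)-6-vinyl-5,6-dihydro-2H-pyran-2-one
Conditions: first-generation Grubbs catalyst RuCl2(=CHPh)(PCy3)2 (5 mol%), Ti(O-i-Pr)4 (0.3 equiv), CH2Cl2 (0.01 M), 40 °C
Reagents that add atoms: none
Why: Ring-closing metathesis, in which the catalyst loads on the unhindered allyl terminus and closes onto the acrylate to the six-membered enoate in preference to the butenolide (which would need the hindered, oxygen-bearing vinyl group), so the vinyl group is kept as the handle for step 15.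

**Step 15**
Reactants: 18 (2R)-1-[(4R,6R)-2,2-dimethyl-6-(2-phenylethyl)-1,3-dioxan-4-yl]pent-4-en-2-yl acetate; 23 (S)-6-vinyl-5,6-dihydro-2H-pyran-2-one (2.5 equiv)
Product: 24 (2R,4E)-1-[(4R,6R)-2,2-dimethyl-6-(2-phenylethyl)-1,3-dioxan-4-yl]-5-[(2S)-6-oxo-3,6-dihydro-2H-pyran-2-yl]pent-4-en-2-yl acetate
Conditions: second-generation Hoveyda–Grubbs catalyst RuCl2(=CH-C6H4-2-O-i-Pr)(H2IMes) (5–10 mol%), CH2Cl2, 40 °C
Reagents that add atoms: none
Why: Olefin cross-metathesis between a terminal alkene that homodimerises fast and reversibly (18) and an oxygen-bearing secondary allylic vinyl group that homodimerises slowly (23) should give the heterodimer as the thermodynamically preferred E-alkene, while the conjugated endocyclic enoate is too electron-poor and hindered to take part.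

**Step 16**
Reactants: 24 (2R,4E)-1-[(4R,6R)-2,2-dimethyl-6-(2-phenylethyl)-1,3-dioxan-4-yl]-5-[(2S)-6-oxo-3,6-dihydro-2H-pyran-2-yl]pent-4-en-2-yl acetate
Product: 25 (1E,4R,6R,8R)-6,8-dihydroxy-1-[(2S)-6-oxo-3,6-dihydro-2H-pyran-2-yl]-10-phenyldec-1-en-4-yl acetate (target)
Conditions: AcOH/H2O (4:1), 25–35 °C
Reagents that add atoms: none
Why: Acid-catalysed hydrolysis of the isopropylidene ketal with a weak acid near room temperature should free the C6'/C8' diol without the base-promoted 1,3-acetyl shift from O4', lactone opening or conjugate addition, and no stereocentre is involved.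

**Compound list**
(The descriptor at dioxane C6 in 13/14 and at dioxane C4 in 15/16/17/18 changes by CIP priority only; no centre is inverted.)

1 | chloroacetaldehyde | ClCC=O | starting material
2 | acetaldehyde | CC=O | starting material
3 | (S)-4-chloro-3-hydroxybutanal | ClC[C@@H](O)CC=O | intermediate
4 | (3R,5S)-6-chloro-3,5-dihydroxyhexanal | ClC[C@@H](O)C[C@@H](O)CC=O | intermediate
5 | (4R,6S)-6-(chloromethyl)tetrahydro-2H-pyran-2,4-diol (anomeric mixture) | ClC[C@@H]1C[C@@H](O)CC(O)O1 | intermediate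
6 | (4R,6S)-6-(chloromethyl)-4-hydroxytetrahydro-2H-pyran-2-one | ClC[C@@H]1C[C@@H](O)CC(=O)O1 | intermediate
7 | methyl 2-[(4R,6S)-6-(chloromethyl)-2,2-dimethyl-1,3-dioxan-4-yl]acetate | ClC[C@@H]1C[C@H](CC(=O)OC)OC(C)(C)O1 | intermediate
8 | methyl 2-[(4R,6S)-6-(acetoxymethyl)-2,2-dimethyl-1,3-dioxan-4-yl]acetate | CC(=O)OC[C@@H]1C[C@H](CC(=O)OC)OC(C)(C)O1 | intermediate
9 | methyl 2-[(4R,6S)-6-(hydroxymethyl)-2,2-dimethyl-1,3-dioxan-4-yl]acetate | OC[C@@H]1C[C@H](CC(=O)OC)OC(C)(C)O1 | intermediate
10 | methyl 2-[(4R,6S)-6-formyl-2,2-dimethyl-1,3-dioxan-4-yl]acetate | O=C[C@@H]1C[C@H](CC(=O)OC)OC(C)(C)O1 | intermediate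
11 | benzyltriphenylphosphonium chloride | [Cl-].C(c1ccccc1)[P+](c1ccccc1)(c1ccccc1)c1ccccc1 | starting material
12 | benzylidenetriphenylphosphorane | C(=P(c1ccccc1)(c1ccccc1)c1ccccc1)c1ccccc1 | intermediate
13 | methyl 2-[(4R,6S)-2,2-dimethyl-6-(2-phenylethenyl)-1,3-dioxan-4-yl]acetate (E/Z mixture) | C(=Cc1ccccc1)[C@@H]1C[C@H](CC(=O)OC)OC(C)(C)O1 | intermediate
14 | methyl 2-[(4R,6R)-2,2-dimethyl-6-(2-phenylethyl)-1,3-dioxan-4-yl]acetate | c1ccccc1CC[C@@H]1C[C@H](CC(=O)OC)OC(C)(C)O1 | intermediate
15 | 2-[(4R,6R)-2,2-dimethyl-6-(2-phenylethyl)-1,3-dioxan-4-yl]acetaldehyde | c1ccccc1CC[C@@H]1C[C@H](CC=O)OC(C)(C)O1 | intermediate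
16 | (2R)-1-[(4S,6R)-2,2-dimethyl-6-(2-phenylethyl)-1,3-dioxan-4-yl]pent-4-en-2-yl bis[(1S,2R,3S,5S)-2,6,6-trimethylbicyclo[3.1.1]heptan-3-yl]borinate | C=CC[C@@H](OB([C@@H]1[C@@H](C)[C@@H]2C[C@H](C1)C2(C)C)[C@@H]1[C@@H](C)[C@@H]2C[C@H](C1)C2(C)C)C[C@H]1C[C@@H](CCc2ccccc2)OC(C)(C)O1 | intermediate
17 | (2R)-1-[(4S,6R)-2,2-dimethyl-6-(2-phenylethyl)-1,3-dioxan-4-yl]pent-4-en-2-ol | C=CC[C@@H](O)C[C@H]1C[C@@H](CCc2ccccc2)OC(C)(C)O1 | intermediate
18 | (2R)-1-[(4R,6R)-2,2-dimethyl-6-(2-phenylethyl)-1,3-dioxan-4-yl]pent-4-en-2-yl acetate | C=CC[C@@H](OC(C)=O)C[C@H]1C[C@@H](CCc2ccccc2)OC(C)(C)O1 | intermediate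
19 | acrolein | C=CC=O | starting material
20 | (3S)-hexa-1,5-dien-3-yl bis[(1R,2S,3R,5R)-2,6,6-trimethylbicyclo[3.1.1]heptan-3-yl]borinate | C=C[C@@H](OB([C@H]1[C@H](C)[C@H]2C[C@@H](C1)C2(C)C)[C@H]1[C@H](C)[C@H]2C[C@@H](C1)C2(C)C)CC=C | intermediate
21 | (S)-hexa-1,5-dien-3-ol | C=C[C@@H](O)CC=C | intermediate
22 | (S)-hexa-1,5-dien-3-yl prop-2-enoate | C=C[C@@H](OC(=O)C=C)CC=C | intermediate
23 | (S)-6-vinyl-5,6-dihydro-2H-pyran-2-one | C=C[C@@H]1CC=CC(=O)O1 | intermediate
24 | (2R,4E)-1-[(4R,6R)-2,2-dimethyl-6-(2-phenylethyl)-1,3-dioxan-4-yl]-5-[(2S)-6-oxo-3,6-dihydro-2H-pyran-2-yl]pent-4-en-2-yl acetate | CC(=O)O[C@H](C/C=C/[C@@H]1CC=CC(=O)O1)C[C@H]1C[C@@H](CCc2ccccc2)OC(C)(C)O1 | intermediate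
25 | (1E,4R,6R,8R)-6,8-dihydroxy-1-[(2S)-6-oxo-3,6-dihydro-2H-pyran-2-yl]-10-phenyldec-1-en-4-yl acetate | CC(=O)O[C@H](C/C=C/[C@@H]1CC=CC(=O)O1)C[C@H](O)C[C@H](O)CCc1ccccc1 | target

**Step count**
Total steps: 16. Longest linear sequence: 13 (steps 1–11, 15, 16); the lactone branch is steps 12–14.

**Steps most likely to fail**

1. Step 1. The enzyme may be deactivated by the two electrophilic aldehydes, or the cascade may stall after the first addition so that the mono-adduct accumulates. The fallback gives up the aldolase and reaches the same lactone chemically. It does not set out from a numbered compound (1 and 2 are abandoned) but from purchasable ethyl (S)-4-chloro-3-hydroxybutanoate F1. Claisen condensation with excess lithium enolate of tert-butyl acetate (LiN(i-Pr)2, THF, −40 °C) should give tert-butyl (5S)-6-chloro-5-hydroxy-3-oxohexanoate F2. Chelation-controlled syn reduction (Et2BOMe, NaBH4, THF/MeOH, −78 °C, Narasaka–Prasad) should then give tert-butyl (3R,5S)-6-chloro-3,5-dihydroxyhexanoate F3. CF3CO2H in CH2Cl2 would cleave the tert-butyl ester and lactonise the δ-hydroxy acid, so the route is rejoined at 6.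

2. Step 15. Productive metathesis at the hindered, oxygen-bearing vinyl group of 23 may be slow, so that homodimerisation of 18 and catalyst decay outrun the cross-coupling. The fallback builds the lactone on the chain instead and sets out from 18.
   - Cross-metathesis with crotonaldehyde (excess, second-generation Grubbs catalyst RuCl2(=CHPh)(PCy3)(H2IMes), CH2Cl2, 40 °C), a reliably reactive partner, should give (2R,4E)-1-[(4R,6R)-2,2-dimethyl-6-(2-phenylethyl)-1,3-dioxan-4-yl]-6-oxohex-4-en-2-yl acetate F4.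
   - Brown allylboration with (−)-Ipc2B(allyl) (Et2O, −78 °C) would pass through the diisopinocampheylborinate F5. Oxidation with H2O2 at pH 7, buffered to spare the acetate, should give (2R,4E,6S)-1-[(4R,6R)-2,2-dimethyl-6-(2-phenylethyl)-1,3-dioxan-4-yl]-6-hydroxynona-4,8-dien-2-yl acetate F6.
   - Acryloyl chloride/Et3N should give the acrylate (2R,4E,6S)-2-acetoxy-1-[(4R,6R)-2,2-dimethyl-6-(2-phenylethyl)-1,3-dioxan-4-yl]nona-4,8-dien-6-yl prop-2-enoate F7.
   - Ring-closing metathesis (first-generation Grubbs catalyst RuCl2(=CHPh)(PCy3)2, CH2Cl2, 40 °C) between the acrylate and the terminal allyl group returns to the route at 24.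

3. Step 4. Substitution at the β-oxygenated primary carbon may be slow, so that at the temperature needed, acetate attack on the methyl ester or elimination competes. The fallback avoids the chloride displacement, the aldehyde and the Wittig reaction altogether, and sets out from 6.
   - K2CO3 in MeOH at 0 °C should open the lactone, and the liberated C5 alkoxide should close onto CH2Cl to give methyl (3R)-3-hydroxy-4-[(2S)-oxiran-2-yl]butanoate F8.
   - Copper-catalysed opening at the terminal epoxide carbon with BnMgCl (2.5 equiv, CuI 10 mol%, THF, −40 °C) should give methyl (3R,5R)-3,5-dihydroxy-7-phenylheptanoate F9 with C8' untouched. Partial lactonisation of F9 would not matter.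
   - Me2C(OMe)2/MeOH/p-TsOH, as in step 3, would return to the route at 14, replacing steps 3–8.

**Further compounds**
F1 | step 1 | ethyl (S)-4-chloro-3-hydroxybutanoate | ClC[C@@H](O)CC(=O)OCC
F2 | step 1 | tert-butyl (5S)-6-chloro-5-hydroxy-3-oxohexanoate | ClC[C@@H](O)CC(=O)CC(=O)OC(C)(C)C
F3 | step 1 | tert-butyl (3R,5S)-6-chloro-3,5-dihydroxyhexanoate | ClC[C@@H](O)C[C@@H](O)CC(=O)OC(C)(C)C
F4 | step 15 | (2R,4E)-1-[(4R,6R)-2,2-dimethyl-6-(2-phenylethyl)-1,3-dioxan-4-yl]-6-oxohex-4-en-2-yl acetate | CC(=O)O[C@H](C/C=C/C=O)C[C@H]1C[C@@H](CCc2ccccc2)OC(C)(C)O1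
F5 | step 15 | (2R,4E,6S)-2-acetoxy-1-[(4R,6R)-2,2-dimethyl-6-(2-phenylethyl)-1,3-dioxan-4-yl]nona-4,8-dien-6-yl bis[(1R,2S,3R,5R)-2,6,6-trimethylbicyclo[3.1.1]heptan-3-yl]borinate | CC(=O)O[C@H](C/C=C/[C@@H](OB([C@H]1[C@H](C)[C@H]2C[C@@H](C1)C2(C)C)[C@H]1[C@H](C)[C@H]2C[C@@H](C1)C2(C)C)CC=C)C[C@H]1C[C@@H](CCc2ccccc2)OC(C)(C)O1
F6 | step 15 | (2R,4E,6S)-1-[(4R,6R)-2,2-dimethyl-6-(2-phenylethyl)-1,3-dioxan-4-yl]-6-hydroxynona-4,8-dien-2-yl acetate | CC(=O)O[C@H](C/C=C/[C@@H](O)CC=C)C[C@H]1C[C@@H](CCc2ccccc2)OC(C)(C)O1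
F7 | step 15 | (2R,4E,6S)-2-acetoxy-1-[(4R,6R)-2,2-dimethyl-6-(2-phenylethyl)-1,3-dioxan-4-yl]nona-4,8-dien-6-yl prop-2-enoate | CC(=O)O[C@H](C/C=C/[C@@H](OC(=O)C=C)CC=C)C[C@H]1C[C@@H](CCc2ccccc2)OC(C)(C)O1
F8 | step 4 | methyl (3R)-3-hydroxy-4-[(2S)-oxiran-2-yl]butanoate | C1O[C@H]1C[C@@H](O)CC(=O)OC
F9 | step 4 | methyl (3R,5R)-3,5-dihydroxy-7-phenylheptanoate | c1ccccc1CC[C@@H](O)C[C@@H](O)CC(=O)OC
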